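I decided to read these plateaus as the end of a race for G, not as the death of X, so the thing to watch in a repeat is the ratio of the charges and how high c_G starts, not the clock.

| flask | G | X | remark | time |
|---|---|---|---|---|
| Saturday's | 0.10 M | 0.083 mM | run made earlier |  |
| Thursday's | 0.10 M | 0.19 mM | run made earlier |  |
| Wednesday's | 0.16 M | 0.10 mM | run made earlier |  |
| north | 0.30 M | 0.30 mM |  | 120 h |
| north-west | 0.10 M | 0.10 mM |  | 40 h |

| Saturday's: time / h | Saturday's: D / % | Thursday's: time / h | Thursday's: D / % | Wednesday's: time / h | Wednesday's: D / % |
|---|---|---|---|---|---|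
| 3.00 | 77.7 | 8.00 | 87.7 | 8.00 | 71.5 |
| 6.00 | 77.7 | 15.0 | 88.2 | 15.0 | 71.2 |
| 12.0 | 77.5 | 25.0 | 88.1 | 25.0 | 70.6 |
| 20.0 | 78.1 | 30.0 | 88.3 | 30.0 | 71.2 |
| 40.0 | 77.7 | 40.0 | 88.3 | 40.0 | 70.8 |

(readings scatter by 0.3 percentage points)



* which of the two ends with the higher amount of D, in percent of the G charged ("neither" if they lie within 2 percentage points) (north / north-west / neither)
* D at the end, in percent of the G charged, north
* D at the end, in percent of the G charged, north-west

This is my own reckoning. In the first instants c_G stands at its charge, and X turns G into D at a rate that goes with c_X. A second loss of G, which I took as second order in G, competes, and the ratio of its rate to that of D goes with c_G/c_X. Through the middle c_G falls, so the split tilts towards D, while c_X holds if X is a true catalyst. The end is the sum of that race, a flat line: Saturday's flask reads 77.7 % at 3.00 h and 77.7 % at 40.0 h.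

Let u be the starting ratio of loss to D, a selectivity figure. Integrating the split gives the final fraction of D as Y = ln(1 + u)/u, close to (6 + u)/(6 + 4u), and I use this second form both ways.

The mean plateaus are 77.7 % on Saturday, 88.1 % on Thursday and 71.1 % on Wednesday. I define the loss coefficient s = u·c_X/c_G, the u that one unit of charge ratio buys. Saturday reads 5.25 × 10⁻⁴ and Thursday 5.36 × 10⁻⁴, although X differs by a factor of 2.29. Their mean at 0.10 M of G is 5.31 × 10⁻⁴. Wednesday, at 0.16 M, reads 5.89 × 10⁻⁴, higher, as if the step to D saturates.

North and north-west carry the same charge ratio, so in my reckoning they differ through s. Carried on in a straight line, beyond Wednesday's c_G, s reaches 7.25 × 10⁻⁴ for north. So u is 0.725 and D 75.6 % in north, and u is 0.531 and D 80.4 % in north-west. That is a gap of 4.8 percentage points towards north-west, against the margin of 2 points.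

The forecast differs from mine. It says north, with north at 87.5 % (82.5 % to 89 %) and north-west at 83.5 % (80.5 % to 85.5 %), on the ground that “each run stops because the enzyme's capacity runs out”.

The flask gave 75.6 % in north and 80.5 % in north-west, so north-west leads.

    G + X → D + X, rate k1*[G]*[X]/(1 + ([G]/Km1)) (0.270 M, k = 1.60 × 10⁵ L mol⁻¹ h⁻¹)
    2 G → Z (k = 34.0 L mol⁻¹ h⁻¹)

North ended with X at 100 % and G, the limiting reagent, at 0 %; Z held 24.4 % of the G charged, two G in each Z. The main reason for the shortfall is the reaction of 2 G to Z: without it, north gives 100 % and north-west 100 %. With the denominator term of the step to D taken away instead, north gives 83.3 % and north-west 83.3 %. That term, part of the shortfall, costs north 7.7 points and north-west 2.9 points.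

For north-west with X at 2.5 × 10⁻⁵ M, s gives u = 2.12 and D 56.1 %; that flask gave 54.6 %.

The runs were generated by integration with made-up constants.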